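**Strategy.** The furan (O1, C2–H, C3 bearing the side chain, C4–H, C5 bearing the arene) is disconnected at C3=C4. The two carbons flanking this bond, C2 and C5, are both bound to O1, so the ring can be closed by ring-closing metathesis of a mixed acetal. C2 is an acetal carbon whose ethoxy group later leaves to aromatise; C5 is a benzylic allyl ether carbon. One operation closes the five-membered ring and forms C3=C4 without any oxidant. The precursor joins an (R)-configured 2-methylene acetal carrying the isovalerate, made by CBS reduction, to a racemic aryl vinyl carbinol. The quinone stays masked as a dimethoxyarene until the last step.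

Key step: step 7

Remark on the chemistry: the carbinol carbon is (R) in every chiral compound (CIP order O > alkenyl or furyl carbon > CH2 > H). Compounds 12, 13 and 14 are stereorandom at the acetal carbon, 13 and 14 also at the benzylic carbon; both carbons become sp2 in step 8, so the mixtures converge.

**Step 1**
Reactants: 1 2,5-dimethoxybenzaldehyde
Product: 2 rac-1-(2,5-dimethoxyphenyl)prop-2-en-1-ol
Conditions: vinylmagnesium bromide (1.2 equiv), THF, 0 °C; sat. aq NH4Cl
Reagents that add atoms: vinylmagnesium bromide, C=C[Mg]Br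
Why: Grignard 1,2-addition of a vinyl nucleophile to an aromatic aldehyde; the benzylic stereocentre is left racemic on purpose because it is flattened in step 8.

**Step 2**
Reactants: 3 4-methylpent-3-enoic acid
Product: 4 N-methoxy-N,4-dimethylpent-3-enamide
Conditions: CDI (1.1 equiv), CH2Cl2, rt; then MeNHOMe·HCl (1.2 equiv), rt
Reagents that add atoms: N,O-dimethylhydroxylamine hydrochloride, CNOC.Cl
Why: Weinreb amide formation through the acyl imidazolide; neutral activation avoids an acid chloride that could pull the β,γ-olefin into conjugation.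

**Step 3**
Reactants: 5 2-bromo-3,3-diethoxyprop-1-ene; 4 N-methoxy-N,4-dimethylpent-3-enamide
Product: 8 2-(diethoxymethyl)-6-methylhepta-1,5-dien-3-one, via lithiated acrolein acetal 6 (not isolated), via tetrahedral lithium adduct 7 (not isolated)
Conditions: 5 (1.2 equiv), t-BuLi (2.4 equiv), Et2O, −78 °C; then 4 in THF, −78 °C; quench at −78 °C with cold sat. aq NH4Cl
Reagents that add atoms: none
Why: Bromine–lithium exchange followed by Weinreb ketone synthesis; the chelated adduct 7 survives until the cold quench, which prevents a second addition and limits enolisation, olefin migration and conjugate addition of the released amine to the enone.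

**Step 4**
Reactants: 8 2-(diethoxymethyl)-6-methylhepta-1,5-dien-3-one
Product: 9 (R)-2-(diethoxymethyl)-6-methylhepta-1,5-dien-3-ol
Conditions: (S)-2-methyl-CBS-oxazaborolidine [(S)-1-methyl-3,3-diphenyltetrahydro-1H,3H-pyrrolo[1,2-c][1,3,2]oxazaborole, C18H20BNO] (0.2 equiv), catecholborane (1.5 equiv), toluene, −78 °C; MeOH, then dilute aq NaOH wash
Reagents that add atoms: none
Why: Corey–Bakshi–Shibata reduction; the ketone binds the catalyst boron anti to the larger α-branched alkenyl group, so the (S)-catalyst should deliver hydride to the face giving the (R)-alcohol (alkenyl large, primary alkyl small, as with aryl alkyl ketones), and catecholborane at −78 °C should leave the olefins and the acetal alone.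

**Step 5**
Reactants: 9 (R)-2-(diethoxymethyl)-6-methylhepta-1,5-dien-3-ol; 10 3-methylbutanoyl chloride
Product: 11 (R)-2-(diethoxymethyl)-6-methylhepta-1,5-dien-3-yl 3-methylbutanoate
Conditions: 10 (1.5 equiv), pyridine (3 equiv), 4-(dimethylamino)pyridine (0.1 equiv), CH2Cl2, 0 °C to rt
Reagents that add atoms: none
Why: Nucleophile-catalysed acylation of a secondary allylic alcohol with an acid chloride; the basic medium preserves the acetal, and the C–O bond at the stereocentre is not broken.

**Step 6**
Reactants: 11 (R)-2-(diethoxymethyl)-6-methylhepta-1,5-dien-3-yl 3-methylbutanoate; 2 rac-1-(2,5-dimethoxyphenyl)prop-2-en-1-ol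
Product: 13 (3R)-2-{ethoxy[1-(2,5-dimethoxyphenyl)prop-2-en-1-yloxy]methyl}-6-methylhepta-1,5-dien-3-yl 3-methylbutanoate (four diastereomers), via collidinium triflate salt 12 (not isolated)
Conditions: Et3SiOTf (1.5 equiv), 2,4,6-collidine (3 equiv), CH2Cl2, 0 °C; then 2 (2.5 equiv), 0 °C to rt; sat. aq NaHCO3; chromatography on Et3N-deactivated silica
Reagents that add atoms: none
Why: Mixed-acetal formation by silyl triflate/pyridine activation of a dialkyl acetal; one ethoxy group leaves as Et3SiOEt, collidine traps the oxocarbenium ion as pyridinium salt 12, and alcohol 2 then displaces collidine under buffered conditions, so exactly one ethoxy group is exchanged and the acid-labile benzylic allylic alcohol never meets a Brønsted acid.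

**Step 7**
Reactants: 13 the mixed acetal (four diastereomers)
Product: 14 (1R)-1-[5-(2,5-dimethoxyphenyl)-2-ethoxy-2,5-dihydrofuran-3-yl]-4-methylpent-3-en-1-yl 3-methylbutanoate (mixture at ring C2 and C5)
Conditions: second-generation Grubbs catalyst [RuCl2(=CHPh)(PCy3)(H2IMes)] (10 mol%), toluene (0.005 M), 70 °C, argon sparge; filtration through Et3N-deactivated silica
Reagents that add atoms: none
Why: Ring-closing olefin metathesis: the ruthenium benzylidene exchanges onto the monosubstituted vinyl group of the aryl allyl ether, the new alkylidene adds across the 1,1-disubstituted olefin to a ruthenacyclobutane, and cycloreversion releases the C3=C4 bond and, on turnover, ethylene. The closest known reaction type is metathesis closure of mixed allylic acetals to 2-alkoxy-2,5-dihydrofurans that are aromatised afterwards by acid. The one ring is closed as a five-membered ring (O1, C2, C3, C4, C5) by intramolecular metathesis across a three-atom tether (C5–O1–C2), which favours cyclisation entropically over intermolecular reaction. No stereocentre is formed; the (R) carbinol carbon is a spectator, and the acetal and benzylic carbons need no control because step 8 flattens both. The step needs chemoselectivity among three olefins and against cross-metathesis: the catalyst can load only at the vinyl group, since the gem-disubstituted and the trisubstituted prenyl olefins are too hindered to initiate and closure onto the prenyl olefin would demand an eight-membered cyclic diene. High dilution with removal of ethylene is meant to suppress dimerisation at the vinyl group.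

**Step 8**
Reactants: 14 the 2-ethoxy-2,5-dihydrofuran
Product: 15 (1R)-1-[5-(2,5-dimethoxyphenyl)furan-3-yl]-4-methylpent-3-en-1-yl 3-methylbutanoate
Conditions: pyridinium p-toluenesulfonate (0.2 equiv), CH2Cl2, rt
Reagents that add atoms: none
Why: Acid-catalysed 1,4-elimination of ethanol (aromatisation of a 2-alkoxy-2,5-dihydrofuran); loss of ethanol gives a cyclic oxocarbenium ion that sheds the doubly activated C5 proton, and the gain in aromaticity allows an acid too weak to ionise the furylic ester.

**Step 9**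
Reactants: 15 the dimethoxyaryl furan
Product: 16 (1R)-1-[5-(3,6-dioxocyclohexa-1,4-dien-1-yl)furan-3-yl]-4-methylpent-3-en-1-yl 3-methylbutanoate
Conditions: (NH4)2Ce(NO3)6 (2.5 equiv), MeCN/H2O (2:1), 0 °C, short reaction time
Reagents that add atoms: water, O
Why: Oxidative demethylation of a para-dimethoxyarene by tetravalent cerium; two one-electron oxidations with ipso attack of water and loss of methanol at each methoxy-bearing carbon give the 1,4-benzoquinone, and brief cold exposure to a limited amount of oxidant is meant to spare the furan, the prenyl olefin and the ester.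

**Compound list**
1 | 2,5-dimethoxybenzaldehyde | COc1ccc(OC)c(C=O)c1 | starting material
2 | rac-1-(2,5-dimethoxyphenyl)prop-2-en-1-ol | C=CC(O)c1cc(OC)ccc1OC | intermediate
3 | 4-methylpent-3-enoic acid | CC(C)=CCC(=O)O | starting material
4 | N-methoxy-N,4-dimethylpent-3-enamide | CC(C)=CCC(=O)N(C)OC | intermediate
5 | 2-bromo-3,3-diethoxyprop-1-ene | C=C(Br)C(OCC)OCC | starting material
6 | (3,3-diethoxyprop-1-en-2-yl)lithium, formed in situ | [Li]C(=C)C(OCC)OCC | intermediate
7 | lithium 2-(diethoxymethyl)-3-[methoxy(methyl)amino]-6-methylhepta-1,5-dien-3-olate, formed in situ | CC(C)=CCC(O[Li])(N(C)OC)C(=C)C(OCC)OCC | intermediate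
8 | 2-(diethoxymethyl)-6-methylhepta-1,5-dien-3-one | CC(C)=CCC(=O)C(=C)C(OCC)OCC | intermediate
9 | (R)-2-(diethoxymethyl)-6-methylhepta-1,5-dien-3-ol | CC(C)=CC[C@@H](O)C(=C)C(OCC)OCC | intermediate
10 | 3-methylbutanoyl chloride | CC(C)CC(Cl)=O | starting material
11 | (R)-2-(diethoxymethyl)-6-methylhepta-1,5-dien-3-yl 3-methylbutanoate | CC(C)=CC[C@@H](OC(=O)CC(C)C)C(=C)C(OCC)OCC | intermediate
12 | 1-{(3R)-1-ethoxy-2-methylene-3-(3-methylbutanoyloxy)-6-methylhept-5-en-1-yl}-2,4,6-trimethylpyridinium triflate, formed in situ, mixture at the N,O-acetal carbon | CC(C)=CC[C@@H](OC(=O)CC(C)C)C(=C)C(OCC)[n+]1c(C)cc(C)cc1C.[O-]S(=O)(=O)C(F)(F)F | intermediate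
13 | (3R)-2-{ethoxy[1-(2,5-dimethoxyphenyl)prop-2-en-1-yloxy]methyl}-6-methylhepta-1,5-dien-3-yl 3-methylbutanoate, mixture at the acetal and benzylic carbons | CC(C)=CC[C@@H](OC(=O)CC(C)C)C(=C)C(OCC)OC(C=C)c1cc(OC)ccc1OC | intermediate
14 | (1R)-1-[5-(2,5-dimethoxyphenyl)-2-ethoxy-2,5-dihydrofuran-3-yl]-4-methylpent-3-en-1-yl 3-methylbutanoate, mixture at ring C2 and C5 | CC(C)=CC[C@@H](OC(=O)CC(C)C)C1=CC(c2cc(OC)ccc2OC)OC1OCC | intermediate
15 | (1R)-1-[5-(2,5-dimethoxyphenyl)furan-3-yl]-4-methylpent-3-en-1-yl 3-methylbutanoate | CC(C)=CC[C@@H](OC(=O)CC(C)C)c1coc(-c2cc(OC)ccc2OC)c1 | intermediate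
16 | (1R)-1-[5-(3,6-dioxocyclohexa-1,4-dien-1-yl)furan-3-yl]-4-methylpent-3-en-1-yl 3-methylbutanoate | CC(C)=CC[C@@H](OC(=O)CC(C)C)c1coc(C2=CC(=O)C=CC2=O)c1 | target

**Totals.** Total step count: 9. Longest linear sequence: 8 steps (3 → 4 → 8 → 9 → 11 → 13 → 14 → 15 → 16).

**Steps most likely to fail**

Step 7. Ring closure onto the gem-disubstituted olefin, which is flanked by two branched carbons, may be slow. Dimerisation at the vinyl group, ruthenium hydride isomerisation of the allyl ether, or catalyst decay could then win. The fallback does not make the furan ring but brings it in. It sets out from Weinreb amide 4 and comes back at furan 15. Commercial 2,4-dibromofuran F1 and (2,5-dimethoxyphenyl)boronic acid F2 would be joined by Suzuki coupling (Pd(PPh3)4, a zerovalent palladium complex, Na2CO3, DME/H2O, 80 °C), which is selective for the more reactive bromide next to oxygen, to give 4-bromo-2-(2,5-dimethoxyphenyl)furan F3. Bromine–lithium exchange (t-BuLi, Et2O, −78 °C) would give [5-(2,5-dimethoxyphenyl)furan-3-yl]lithium F4, which would add to 4 to form the tetrahedral lithium adduct F5 and, after a cold quench, 1-[5-(2,5-dimethoxyphenyl)furan-3-yl]-4-methylpent-3-en-1-one F6. Reduction under the conditions of step 4 (furyl as the large group) should give (R)-1-[5-(2,5-dimethoxyphenyl)furan-3-yl]-4-methylpent-3-en-1-ol F7, and acylation with 10 as in step 5 would return to 15.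

Step 6. The exchange may be diverted by capture of the oxocarbenium ion by the neighbouring ester carbonyl or the prenyl olefin, by attack of the alcohol at the methylene terminus instead of the acetal carbon, or by silylation of 2. The fallback makes the acetal linkage first, on a partner that has neither ester nor prenyl group, and builds the carbinol afterwards. It sets out from 5 and 2 and comes back at 13. Acetal 5 in excess would be activated with Et3SiOTf and 2,4,6-collidine to 1-(2-bromo-1-ethoxyprop-2-en-1-yl)-2,4,6-trimethylpyridinium triflate F8, and 2 as the limiting partner would convert this to 2-[1-(2-bromo-1-ethoxyprop-2-en-1-yloxy)prop-2-en-1-yl]-1,4-dimethoxybenzene F9. Bromine–lithium exchange at −78 °C would give the lithiated mixed acetal F10, which would add to 4 to form the tetrahedral lithium adduct F11 and then 2-{ethoxy[1-(2,5-dimethoxyphenyl)prop-2-en-1-yloxy]methyl}-6-methylhepta-1,5-dien-3-one F12. Reagent-controlled reduction as in step 4 should give the (3R)-alcohol F13, and acylation with 10 would give 13.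

Step 9. The electron-rich 2-arylfuran may be oxidised in competition with the arene, leading to oxidative opening at the free C2–H position, and the acidic oxidant may ionise the furylic ester. The fallback removes the oxidative demethylation by changing the mask of the hydroquinone. It sets out from 11 and comes back at 16. Commercial 2,5-dihydroxybenzaldehyde F14 would be silylated (i-Pr3SiCl, imidazole, DMF) to 2,5-bis(triisopropylsilyloxy)benzaldehyde F15, and vinylmagnesium bromide at −78 °C would give rac-1-[2,5-bis(triisopropylsilyloxy)phenyl]prop-2-en-1-ol F16. Steps 6 to 8, applied to 11 and F16 through salt 12, would give the silylated mixed acetal F17, the silylated 2-ethoxy-2,5-dihydrofuran F18 and the silylated aryl furan F19. Bu4NF buffered with AcOH (THF, 0 °C) would release (1R)-1-[5-(2,5-dihydroxyphenyl)furan-3-yl]-4-methylpent-3-en-1-yl 3-methylbutanoate F20. Ag2O in Et2O would then dehydrogenate this hydroquinone to 16 under neutral conditions.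

**Further compounds**
F1 | step 7 | 2,4-dibromofuran | Brc1coc(Br)c1
F2 | step 7 | (2,5-dimethoxyphenyl)boronic acid | COc1ccc(OC)c(B(O)O)c1
F3 | step 7 | 4-bromo-2-(2,5-dimethoxyphenyl)furan | COc1ccc(OC)c(-c2cc(Br)co2)c1
F4 | step 7 | [5-(2,5-dimethoxyphenyl)furan-3-yl]lithium | COc1ccc(OC)c(-c2cc([Li])co2)c1
F5 | step 7 | lithium 1-[5-(2,5-dimethoxyphenyl)furan-3-yl]-1-[methoxy(methyl)amino]-4-methylpent-3-en-1-olate | CC(C)=CCC(O[Li])(N(C)OC)c1coc(-c2cc(OC)ccc2OC)c1
F6 | step 7 | 1-[5-(2,5-dimethoxyphenyl)furan-3-yl]-4-methylpent-3-en-1-one | CC(C)=CCC(=O)c1coc(-c2cc(OC)ccc2OC)c1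
F7 | step 7 | (R)-1-[5-(2,5-dimethoxyphenyl)furan-3-yl]-4-methylpent-3-en-1-ol | CC(C)=CC[C@@H](O)c1coc(-c2cc(OC)ccc2OC)c1
F8 | step 6 | 1-(2-bromo-1-ethoxyprop-2-en-1-yl)-2,4,6-trimethylpyridinium triflate | C=C(Br)C(OCC)[n+]1c(C)cc(C)cc1C.[O-]S(=O)(=O)C(F)(F)F
F9 | step 6 | 2-[1-(2-bromo-1-ethoxyprop-2-en-1-yloxy)prop-2-en-1-yl]-1,4-dimethoxybenzene | C=C(Br)C(OCC)OC(C=C)c1cc(OC)ccc1OC
F10 | step 6 | {3-ethoxy-3-[1-(2,5-dimethoxyphenyl)prop-2-en-1-yloxy]prop-1-en-2-yl}lithium | [Li]C(=C)C(OCC)OC(C=C)c1cc(OC)ccc1OC
F11 | step 6 | lithium 2-{ethoxy[1-(2,5-dimethoxyphenyl)prop-2-en-1-yloxy]methyl}-3-[methoxy(methyl)amino]-6-methylhepta-1,5-dien-3-olate | CC(C)=CCC(O[Li])(N(C)OC)C(=C)C(OCC)OC(C=C)c1cc(OC)ccc1OC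
F12 | step 6 | 2-{ethoxy[1-(2,5-dimethoxyphenyl)prop-2-en-1-yloxy]methyl}-6-methylhepta-1,5-dien-3-one | CC(C)=CCC(=O)C(=C)C(OCC)OC(C=C)c1cc(OC)ccc1OC
F13 | step 6 | (3R)-2-{ethoxy[1-(2,5-dimethoxyphenyl)prop-2-en-1-yloxy]methyl}-6-methylhepta-1,5-dien-3-ol | CC(C)=CC[C@@H](O)C(=C)C(OCC)OC(C=C)c1cc(OC)ccc1OC
F14 | step 9 | 2,5-dihydroxybenzaldehyde | O=Cc1cc(O)ccc1O
F15 | step 9 | 2,5-bis(triisopropylsilyloxy)benzaldehyde | O=Cc1cc(O[Si](C(C)C)(C(C)C)C(C)C)ccc1O[Si](C(C)C)(C(C)C)C(C)C
F16 | step 9 | rac-1-[2,5-bis(triisopropylsilyloxy)phenyl]prop-2-en-1-ol | C=CC(O)c1cc(O[Si](C(C)C)(C(C)C)C(C)C)ccc1O[Si](C(C)C)(C(C)C)C(C)C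
F17 | step 9 | (3R)-2-{ethoxy[1-(2,5-bis(triisopropylsilyloxy)phenyl)prop-2-en-1-yloxy]methyl}-6-methylhepta-1,5-dien-3-yl 3-methylbutanoate | CC(C)=CC[C@@H](OC(=O)CC(C)C)C(=C)C(OCC)OC(C=C)c1cc(O[Si](C(C)C)(C(C)C)C(C)C)ccc1O[Si](C(C)C)(C(C)C)C(C)C
F18 | step 9 | (1R)-1-{5-[2,5-bis(triisopropylsilyloxy)phenyl]-2-ethoxy-2,5-dihydrofuran-3-yl}-4-methylpent-3-en-1-yl 3-methylbutanoate | CC(C)=CC[C@@H](OC(=O)CC(C)C)C1=CC(c2cc(O[Si](C(C)C)(C(C)C)C(C)C)ccc2O[Si](C(C)C)(C(C)C)C(C)C)OC1OCC
F19 | step 9 | (1R)-1-{5-[2,5-bis(triisopropylsilyloxy)phenyl]furan-3-yl}-4-methylpent-3-en-1-yl 3-methylbutanoate | CC(C)=CC[C@@H](OC(=O)CC(C)C)c1coc(-c2cc(O[Si](C(C)C)(C(C)C)C(C)C)ccc2O[Si](C(C)C)(C(C)C)C(C)C)c1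
F20 | step 9 | (1R)-1-[5-(2,5-dihydroxyphenyl)furan-3-yl]-4-methylpent-3-en-1-yl 3-methylbutanoate | CC(C)=CC[C@@H](OC(=O)CC(C)C)c1coc(-c2cc(O)ccc2O)c1
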